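The data are calculated with constants of no real substance.

Time was the first number I weighed, and it moved the outcome little: in the dusk run at 40 °C, target went from 47.6% at 3.00 min to 48.4% at 6.00 min, a step smaller than the scatter of 1 percentage point.

| flask | starting material | reagent | second substrate | catalyst | temperature | remark | time |
|---|---|---|---|---|---|---|---|
| midnight | 20 mM | 22 mM | 40 mM | 0.20 mM | 25 °C | run made earlier |  |
| autumn | 20 mM | 31 mM | 40 mM | 0.20 mM | 40 °C | run made earlier |  |
| noon | 20 mM | 48 mM | 40 mM | 0.20 mM | 25 °C | run made earlier |  |
| dusk | 30 mM | 22 mM | 40 mM | 0.20 mM | 40 °C | run made earlier |  |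
| birch | 20 mM | 22.0 mM | 40.0 mM (fed, over 4.0 min) | 0.20 mM |  | the addition at 10 °C, then warmed to 40 °C; the feed brings no volume worth counting | 6.0 min |
| larch | 20 mM | 22.0 mM | 40.0 mM | 0.20 mM | 40 °C | everything together at the start | 6.0 min |
| elm | 20 mM | 22.0 mM (fed, over 4.0 min) | 40.0 mM | 0.20 mM | 40 °C | all else is in the flask from the start; the feed brings no volume worth counting | 6.0 min |
| alder | 20 mM | 22.0 mM | 40.0 mM (fed, over 4.0 min) | 0.20 mM | 40 °C | all else is in the flask from the start; the feed brings no volume worth counting | 6.0 min |

| run | time / min | target / % | starting material / % |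
|---|---|---|---|
| midnight | 1.00 | 50.5 | 47.9 |
| midnight | 2.00 | 64.2 | 33.4 |
| midnight | 3.00 | 67.6 | 28.8 |
| midnight | 6.00 | 69.3 | 26.6 |
| midnight | 12.0 | 70.0 | 23.3 |
| autumn | 1.33 | 65.2 | 26.2 |
| autumn | 2.50 | 71.9 | 21.5 |
| autumn | 4.00 | 75.3 | 16.7 |
| autumn | 5.00 | 74.9 | 15.6 |
| autumn | 6.00 | 78.6 | 15.5 |
| noon | 1.00 | 79.9 | 15.8 |
| noon | 2.00 | 88.7 | 5.5 |
| noon | 3.00 | 93.2 | 2.9 |
| noon | 6.00 | 94.5 | 0 |
| noon | 12.0 | 92.8 | 1.9 |
| dusk | 0.500 | 32.0 | 64.7 |
| dusk | 1.50 | 44.6 | 50.3 |
| dusk | 3.00 | 47.6 | 47.9 |
| dusk | 4.00 | 47.5 | 47.9 |
| dusk | 6.00 | 48.4 | 45.0 |

(each reading ± 1 percentage point)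



- the flask that comes out highest in amount of target, in percent of the starting material charged, or "all alike" when all lie within 1.5 percentage points (birch / larch / elm / alder / all alike)
- target at the end, in percent of the starting material charged, birch
- target at the end, in percent of the starting material charged, larch
- target at the end, in percent of the starting material charged, elm
- target at the end, in percent of the starting material charged, alder

Next I weighed the share of converted starting material that became target. It read 0.930 in autumn and 0.880 in dusk, so it could shift an answer by their ratio, 1.06.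

The reagent lost weighed more than that. Dusk stopped with 45.0% of its starting material standing, so I treated reagent as the limiting reagent and wrote its balance: reagent spent equals starting material converted plus a loss constant times the logarithm of charged over left. The autumn readings give that constant as 7.56 mM, which is 37.8% of the starting material charged, per lifetime of starting material. Dusk reads 6.89 mM.

I assumed, unproven, that the loss went to second substrate, so I divided by its charge. This gave an exchange rate, the loss constant per unit of second substrate present, a selectivity factor of 0.189.

The balance holds no reagent level, so I expected elm to stay beside larch. For alder, the first dusk reading gives a lifetime of starting material of 1.15 min. After that time the feed has brought 11.5 mM of second substrate, so the constant is 2.17 mM. Allowing two lifetimes, I reckoned that alder would lose 4.34 mM of reagent, and my reckoning gives 77.7% target. Birch has the same feed, made at 10 °C before the warming to 40 °C, and midnight at 25 °C reads a constant of 4.57 mM, less than the autumn constant, so I placed birch on top.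

The forecast also chose birch, with 73% for birch, 61% for larch, 59% for elm and 61% for alder, where it chose to “assume roughly neutral, with wide uncertainty”. There my figure stands higher than the forecast's.

    second substrate + reagent + catalyst → catalyst + second product (k = 1300 /M²/s, Ea = 36.0 kJ/mol)
    target + catalyst ⇌ isomer of the product + catalyst, rate k2*[catalyst]*[target] forward; the back reaction follows from the equilibrium constant (K = 0.120, k = 39.0 /M/s, Ea = 37.0 kJ/mol, ΔH = 32.0 kJ/mol)
    starting material + reagent + catalyst → catalyst + target (k = 5800 /M²/s, Ea = 9.00 kJ/mol)
    (constants at 40 °C)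

Birch came out highest at 76.9%, with larch at 59.3%, elm at 58.2% and alder at 75.4%, which is 14 points above the forecast. At 6.00 min alder held 4.87 mM of second product against the 4.34 mM I had allowed, and larch held 8.68 mM. A neighbour like elm, with 10 mM of second substrate and 18.8% of its starting material left, is given a loss of 3.16 mM by the exchange rate; that flask held 3.12 mM of second product.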